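**Retrosynthetic overview**
- Ring C: open the enol-ether C–O bond of the dihydropyranone to the δ-hydroxy-β-diketone. Cut its C3–C4 bond (Claisen) into a side-chain methyl ester and free (S)-4-hydroxypentan-2-one, used as its O,C-dianion. Chain extension and ring closure run in one flask without protecting groups.
- Aryl–CH2 bond (Negishi): 6-iodoeugenin plus the zinc homoenolate of methyl (S)-3-bromo-2-methylpropanoate, which brings in the (R)-methyl centre.
- Ring B: the C6–I bond comes from eugenin by 5-OH-directed iodination. Eugenin opens at the pyrone C–O bond to a symmetric aryl 1,3-diketone, made by Claisen condensation of 2',6'-dihydroxy-4'-methoxyacetophenone with ethyl acetate.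
- Ring order: A is bought, B forms in step 1, C forms in step 5. Both O-heterocycles close as in the polyketide pathway: an internal OH adds to a 1,3-diketone and water is lost.

Assumption: 1, 6 and 9 are taken as catalogue chemicals, with 6 and 9 at 98% ee or better.

**Step 1**
Reactants: 1 2',6'-dihydroxy-4'-methoxyacetophenone; 2 ethyl acetate
Product: 4 eugenin (5-hydroxy-7-methoxy-2-methyl-4H-chromen-4-one), via aryl diketone 3 (not isolated)
Conditions: LiN(SiMe3)2 (4.5 equiv), THF, −78 to −10 °C; 2 (3 equiv), −78 °C to rt; then conc. HCl, MeOH, 60 °C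
Reagents that add atoms: none
Why: Crossed Claisen condensation of fully deprotonated 1 with ethyl acetate builds the pentaketide-type aryl 1,3-diketone 3, and acid then closes ring B by the hemiketalisation–dehydration (cyclodehydration) assumed for the natural chromone; the two phenols of 3 are equivalent by symmetry, so only one chromone can form, and no stereocentre is created.

**Step 2**
Reactants: 4 eugenin
Product: 5 6-iodoeugenin (5-hydroxy-6-iodo-7-methoxy-2-methyl-4H-chromen-4-one)
Conditions: BnMe3N·ICl2 (1.05 equiv), CaCO3 (1.5 equiv), CH2Cl2–MeOH 5:2, rt, dark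
Reagents that add atoms: benzyltrimethylammonium dichloroiodate, C[N+](C)(C)Cc1ccccc1.Cl[I-]Cl
Why: Electrophilic aromatic iodination in a buffered medium, in which the free 5-OH is the strongest activator and steers the iodine donor to its only open ortho carbon C6, the pattern known for 5-hydroxy-7-alkoxy chromones and flavones (C8 attack takes over only when the 5-oxygen is alkylated), while the electron-poor pyrone C3 stays untouched and no stereocentre is formed.

**Step 3**
Reactants: 5 6-iodoeugenin; 6 methyl (2S)-3-bromo-2-methylpropanoate
Product: 8 methyl (2R)-3-(5-hydroxy-7-methoxy-2-methyl-4-oxo-4H-chromen-6-yl)-2-methylpropanoate, via alkylzinc bromide 7 (not isolated)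
Conditions: 6, Zn dust (TMSCl and BrCH2CH2Br activation), LiCl, THF, 45 °C (gives 7, 3 equiv); then 5, Pd(OAc)2 (5 mol %), SPhos (10 mol %), THF, 50 °C
Reagents that add atoms: none
Why: Negishi sp3–sp2 cross-coupling, in which zerovalent palladium formed from Pd(OAc)2 and SPhos inserts into the C–I bond, the ester-stabilised primary alkylzinc 7 transmetalates, and fast reductive elimination from the bulky biarylphosphine complex outruns β-hydride elimination and protonolysis by the chelated 5-OH; the stereocentre lies β to zinc, takes part in no bond change and is carried over from 6 (S becomes R only because the CIP rank of the CH2 group drops).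

**Step 4**
Reactants: 9 ethyl (3S)-3-hydroxybutanoate
Product: 11 (4S)-4-hydroxypentan-2-one, via Weinreb amide 10 (not isolated)
Conditions: MeNH(OMe)·HCl (1.3 equiv), MeMgCl (3.6 equiv), THF, −20 °C; more MeMgCl (2.2 equiv), 0 °C; aq HCl to pH 5
Reagents that add atoms: methylmagnesium chloride, C[Mg]Cl
Why: One-pot Weinreb ketone synthesis, in which the chloromagnesium amide aminolyses the ester faster than MeMgCl adds to it, the chelated tetrahedral adduct of 10 blocks a second addition, and the carbinol centre of the chiral-pool ester is never touched and stays (S).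

**Step 5**
Reactants: 8 methyl (2R)-3-(5-hydroxy-7-methoxy-2-methyl-4-oxo-4H-chromen-6-yl)-2-methylpropanoate; 11 (4S)-4-hydroxypentan-2-one
Product: 14 5-hydroxy-7-methoxy-2-methyl-6-{(2R)-2-[(2S)-2-methyl-4-oxo-3,4-dihydro-2H-pyran-6-yl]propyl}-4H-chromen-4-one (CNP0231471.1), via aldolate dianion 12 (not isolated), via hydroxy diketone 13 (not isolated)
Conditions: 11 (3 equiv), LiN(iPr)2 (6 equiv), THF, −78 to −30 °C (gives 12); 8 premixed with LiN(iPr)2 (1 equiv) in THF, added at −78 °C, then to −10 °C; then 3 M aq HCl, THF, 0 °C to rt
Reagents that add atoms: none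
Why: Proposed new method: the β-alkoxide makes LiN(iPr)2 enolise 11 on the methyl side and, since the carbonyl is already an enolate, retro-aldol cleavage is shut off, so dianion 12 can attack the methyl ester of 8 (whose 5-OH and vinylogous 2-CH3 are merely deprotonated and thereby masked) in a crossed Claisen condensation in which any O-acylation at the alkoxide funnels to the same product by O-to-C acyl transfer, the diketonate formed shields the neighbouring (R)-centre from enolisation, and acid then triggers the biosynthesis-like 6-exo hemiketalisation of the (S)-carbinol onto the C3 ketone of 13 and loss of water to the vinylogous ester, both stereocentres being carried in unchanged from 6 and 9; the closest known chemistry is the acylation of ketone lithium enolates by esters, the regioselective generation of aldolate dianions and the acid cyclodehydration of δ-hydroxy-β-diketones to 2,3-dihydro-4H-pyran-4-ones.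

**Compound list**
1 | 2',6'-dihydroxy-4'-methoxyacetophenone | COc1cc(O)c(C(C)=O)c(O)c1 | starting material
2 | ethyl acetate | CCOC(C)=O | starting material
3 | 1-(2,6-dihydroxy-4-methoxyphenyl)butane-1,3-dione | COc1cc(O)c(C(=O)CC(C)=O)c(O)c1 | intermediate
4 | eugenin, 5-hydroxy-7-methoxy-2-methyl-4H-chromen-4-one | COc1cc2oc(C)cc(=O)c2c(O)c1 | intermediate
5 | 5-hydroxy-6-iodo-7-methoxy-2-methyl-4H-chromen-4-one | COc1cc2oc(C)cc(=O)c2c(O)c1I | intermediate
6 | methyl (2S)-3-bromo-2-methylpropanoate | BrC[C@@H](C)C(=O)OC | starting material
7 | [(2S)-3-methoxy-2-methyl-3-oxopropyl]zinc bromide | Br[Zn]C[C@@H](C)C(=O)OC | intermediate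
8 | methyl (2R)-3-(5-hydroxy-7-methoxy-2-methyl-4-oxo-4H-chromen-6-yl)-2-methylpropanoate | COc1cc2oc(C)cc(=O)c2c(O)c1C[C@@H](C)C(=O)OC | intermediate
9 | ethyl (3S)-3-hydroxybutanoate | CCOC(=O)C[C@H](C)O | starting material
10 | (3S)-3-hydroxy-N-methoxy-N-methylbutanamide | CON(C)C(=O)C[C@H](C)O | intermediate
11 | (4S)-4-hydroxypentan-2-one | CC(=O)C[C@H](C)O | intermediate
12 | dilithium (4S)-pent-1-ene-2,4-diolate | C=C(O[Li])C[C@H](C)O[Li] | intermediate
13 | 5-hydroxy-6-[(2R,7S)-7-hydroxy-2-methyl-3,5-dioxooctyl]-7-methoxy-2-methyl-4H-chromen-4-one | COc1cc2oc(C)cc(=O)c2c(O)c1C[C@@H](C)C(=O)CC(=O)C[C@H](C)O | intermediate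
14 | 5-hydroxy-7-methoxy-2-methyl-6-{(2R)-2-[(2S)-2-methyl-4-oxo-3,4-dihydro-2H-pyran-6-yl]propyl}-4H-chromen-4-one | COc1cc2oc(C)cc(=O)c2c(O)c1C[C@@H](C)C1=CC(=O)C[C@H](C)O1 | target

**Total step count:** 5. **Longest linear sequence:** 4 (steps 1, 2, 3 and 5; step 4 feeds in).

**Steps most likely to fail**

Step 5 carries the most risk.
- The α-branched methyl ester may react slowly with 12.
- Proton shuffling could cause self-aldol reaction of 11 or erode the (R)-centre of 8.
- The deprotonated 2-methyl group of the chromone could be acylated.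
- In acid, the 5-OH could give chroman ketal or spiroketal isomers. These should revert to 14, because 14 keeps both the chelated phenol and the vinylogous ester.

The fallback sets out from 8 and comes back at 13. Treatment of 8 with MeNH(OMe)·HCl and iPrMgCl gives the Weinreb amide F1. This takes up the far less basic dilithio derivative of commercial (S)-pent-4-yn-2-ol (n-BuLi, THF, −78 to 0 °C) to give the ynone F2. Conjugate addition of diethylamine gives the enaminone F3, a masked 1,3-diketone. Aqueous acid hydrolyses F3 to 13, which closes to 14 under the same acid.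

Step 3 is the second risk. The iodide is flanked by OH and OMe, the phenol consumes organozinc, and β-hydride elimination would return 4. The fallback sets out from 5 and comes back at 8. A Heck reaction with methyl methacrylate (Pd(OAc)2, P(o-tol)3, Et3N, DMF, 100 °C) gives the (E)-enoate F4. Asymmetric hydrogenation with [Ir(cod)(tBu-PHOX)]BArF, using the ligand enantiomer that gives the R product, sets the methyl centre on a benchmark substrate class and leaves the chromone double bond alone.

Step 2 is the third risk. The 8-iodide or the 6,8-diiodide could form and would be hard to separate. The fallback sets out from 4 and comes back at 8. Magnesium-mediated ortho-formylation (MgCl2, Et3N, paraformaldehyde, MeCN, reflux) can deliver carbon only next to the phenoxide oxygen, and gives the 6-carbaldehyde F5. Wittig olefination with methyl 2-(triphenylphosphoranylidene)propanoate (toluene, 80 °C) leads to the (E)-enoate F4. The same iridium-catalysed asymmetric hydrogenation then gives 8, so 5 and the cross-coupling are bypassed.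

**Further compounds**
F1 | step 5 | (2R)-3-(5-hydroxy-7-methoxy-2-methyl-4-oxo-4H-chromen-6-yl)-N-methoxy-N,2-dimethylpropanamide | COc1cc2oc(C)cc(=O)c2c(O)c1C[C@@H](C)C(=O)N(C)OC
F2 | step 5 | 5-hydroxy-6-[(2R,7S)-7-hydroxy-2-methyl-3-oxooct-4-yn-1-yl]-7-methoxy-2-methyl-4H-chromen-4-one | COc1cc2oc(C)cc(=O)c2c(O)c1C[C@@H](C)C(=O)C#CC[C@H](C)O
F3 | step 5 | 6-[(2R,4E,7S)-5-(diethylamino)-7-hydroxy-2-methyl-3-oxooct-4-en-1-yl]-5-hydroxy-7-methoxy-2-methyl-4H-chromen-4-one | COc1cc2oc(C)cc(=O)c2c(O)c1C[C@@H](C)C(=O)/C=C(/N(CC)CC)C[C@H](C)O
F4 | step 3 | methyl (2E)-3-(5-hydroxy-7-methoxy-2-methyl-4-oxo-4H-chromen-6-yl)-2-methylprop-2-enoate | COC(=O)/C(C)=C/c1c(OC)cc2oc(C)cc(=O)c2c1O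
F5 | step 2 | 5-hydroxy-7-methoxy-2-methyl-4-oxo-4H-chromene-6-carbaldehyde | COc1cc2oc(C)cc(=O)c2c(O)c1C=O
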